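A direct plan would build the chromone first and attach ring B last: acylation of 3,4,5-trimethoxyphenol A1 to the hydroxyacetophenone A2, enaminone closure to 5,6,7-trimethoxychromone A3, zincation at C2 to the chromonylzinc chloride A4 and Negishi coupling with 4-bromo-2,6-dimethoxyphenol A5. Its weakest steps would be the C2 deprotonation (the 2-metalated pyranone is a β-acylvinyl anion that can ring-open, and the amide base can add at C2), the coupling onto an unprotected electron-rich bromophenol (the acidic OH would protonate the carbon–zinc bond and the phenoxide would slow oxidative addition), and the acylation–enaminone sequence, two steps spent on a bicycle that carries nothing of ring B.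

The route disconnects ring C at C4–C4a. Ring B would enter as an arylpropiolate that already holds C2, C3 and C4; conjugate addition of 3,4,5-trimethoxyphenol would make the O1–C2 bond first, and the pyranone would then be closed at carbon by intramolecular Friedel–Crafts acylation. The step exploits ring A: C4a is one of two symmetry-equivalent ortho carbons of the phenol, ortho to the C5 methoxy and para to the C7 methoxy, so closure should be fast and could give only the 5,6,7-pattern. No chromone is metalated, no aryl–C2 bond is made by coupling, and no organometallic meets a free phenol.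

Key step: step 5

Step 1
Reactants: 1 syringaldehyde (4-hydroxy-3,5-dimethoxybenzaldehyde)
Product: 2 3,5-dimethoxy-4-[(triisopropylsilyl)oxy]benzaldehyde
Conditions: iPr3SiCl (1.2 equiv), imidazole (2.5 equiv), DMF, 25–40 °C
Reagents that add atoms: triisopropylsilyl chloride, CC(C)[Si](Cl)(C(C)C)C(C)C
Why: Imidazole-promoted O-silylation of the phenol (silyl ether formation) should mask the only acidic proton against the ylide and the butyllithium of the next two steps, the bulky silyl group between two methoxy groups resisting both; no stereocentre is formed.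

Step 2
Reactants: 2 3,5-dimethoxy-4-[(triisopropylsilyl)oxy]benzaldehyde
Product: 3 [4-(2,2-dibromoethenyl)-2,6-dimethoxyphenoxy]triisopropylsilane
Conditions: CBr4 (2 equiv), PPh3 (4 equiv), CH2Cl2, 0 °C
Reagents that add atoms: carbon tetrabromide, BrC(Br)(Br)Br
Why: In this Ramirez dibromo-olefination (first stage of the Corey–Fuchs sequence) the ylide Ph3P=CBr2 made in the flask should convert the aldehyde into the 1,1-dibromoalkene by a Wittig reaction, adding the carbon that becomes C3; no stereocentre is formed.

Step 3
Reactants: 3 [4-(2,2-dibromoethenyl)-2,6-dimethoxyphenoxy]triisopropylsilane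
Product: 5 methyl 3-{3,5-dimethoxy-4-[(triisopropylsilyl)oxy]phenyl}prop-2-ynoate, via lithium acetylide 4 (not isolated)
Conditions: n-BuLi (2.1 equiv), THF, −78 °C; then ClCO2Me (1.5 equiv), −78 to 0 °C
Reagents that add atoms: methyl chloroformate, COC(=O)Cl
Why: In the second stage of the Corey–Fuchs sequence bromine–lithium exchange and Fritsch–Buttenberg–Wiechell rearrangement of the carbenoid should give the arylalkyne, which the second equivalent of n-BuLi deprotonates, and C-acylation of the acetylide by the chloroformate (in excess, at −78 °C, to suppress a second addition) installs the carbon that becomes C4; no stereocentre is formed.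

Step 4
Reactants: 5 methyl 3-{3,5-dimethoxy-4-[(triisopropylsilyl)oxy]phenyl}prop-2-ynoate; 6 3,4,5-trimethoxyphenol
Product: 9 (2Z)-3-(4-hydroxy-3,5-dimethoxyphenyl)-3-(3,4,5-trimethoxyphenoxy)prop-2-enoic acid, via silyl ester adduct 7 (not isolated), via hydroxy ester 8 (not isolated)
Conditions: K2CO3 (0.5 equiv), MeCN, 70 °C, N2; evaporate; 2 M aq NaOH (5 equiv), MeOH, 50 °C; then 1 M HCl to pH 3, 0 °C
Reagents that add atoms: sodium hydroxide, [Na+].[OH-]
Why: Base-catalysed oxa-Michael addition of the phenoxide of 6 to the β-carbon of the ynoate should form the O1–C2 aryl vinyl ether bond, anti addition placing the aryloxy group cis to the ester (the Z alkene needed later, any E isomer being carried along because the acid of step 5 equilibrates the two), and hydroxide should then cleave the phenolic silyl ether and saponify the ester, the phenoxide and carboxylate shielding the vinylogous carbonate from addition–elimination; no stereocentre is formed.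

Step 5
Reactants: 9 (2Z)-3-(4-hydroxy-3,5-dimethoxyphenyl)-3-(3,4,5-trimethoxyphenoxy)prop-2-enoic acid
Product: 10 ageconyflavone C [2-(4-hydroxy-3,5-dimethoxyphenyl)-5,6,7-trimethoxy-4H-chromen-4-one]
Conditions: P2O5 in MeSO3H (1:10 w/w, Eaton's reagent), 25–40 °C; ice–water
Reagents that add atoms: none
Why: P2O5/MeSO3H should turn the acid into its mixed anhydride or acylium ion, which is attacked by the ortho carbon of the aryloxy ring (the future C4a) in an intramolecular Friedel–Crafts acylation, and loss of the proton gives the pyranone; the closest known reaction is the acid cyclisation of β-aryloxycinnamic acids to flavones (Ruhemann flavone synthesis) and of aryloxyfumaric acids to chromone-2-carboxylic acids. Ring C is closed at the C4–C4a bond by 6-exo-trig attack of the arene on the activated acyl carbon, possible only from the isomer with aryloxy cis to the acyl group; reversible protonation at C3 gives an oxocarbenium ion with a C2–C3 single bond, so any E isomer should be drained through the Z isomer. No stereocentre is formed. The site on ring A needs no control because the two ortho carbons of the 3,4,5-trimethoxyphenoxy group are equivalent by symmetry, so only the 5,6,7-pattern can arise, and each is ortho to one methoxy (later on C5) and para to another (later on C7), hence strongly activated. The one competing closure, onto C2′ of ring B from the E isomer to a 3-aryloxyindenone, should lose because it forms a strained five-membered ring onto a ring that shares the positive charge of C2, whereas ring A is insulated from that charge by O1. The free 4′-OH and the five methyl ethers, the peri 5-OMe included, should survive this non-nucleophilic acid at 25–40 °C.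

**Compound list**
1 | syringaldehyde (4-hydroxy-3,5-dimethoxybenzaldehyde) | COc1cc(C=O)cc(OC)c1O | starting material
2 | 3,5-dimethoxy-4-[(triisopropylsilyl)oxy]benzaldehyde | COc1cc(C=O)cc(OC)c1O[Si](C(C)C)(C(C)C)C(C)C | intermediate
3 | [4-(2,2-dibromoethenyl)-2,6-dimethoxyphenoxy]triisopropylsilane | COc1cc(C=C(Br)Br)cc(OC)c1O[Si](C(C)C)(C(C)C)C(C)C | intermediate
4 | lithium {3,5-dimethoxy-4-[(triisopropylsilyl)oxy]phenyl}acetylide | [Li]C#Cc1cc(OC)c(O[Si](C(C)C)(C(C)C)C(C)C)c(OC)c1 | intermediate
5 | methyl 3-{3,5-dimethoxy-4-[(triisopropylsilyl)oxy]phenyl}prop-2-ynoate | COC(=O)C#Cc1cc(OC)c(O[Si](C(C)C)(C(C)C)C(C)C)c(OC)c1 | intermediate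
6 | 3,4,5-trimethoxyphenol | COc1cc(O)cc(OC)c1OC | starting material
7 | methyl (2Z)-3-{3,5-dimethoxy-4-[(triisopropylsilyl)oxy]phenyl}-3-(3,4,5-trimethoxyphenoxy)prop-2-enoate | COC(=O)/C=C(\Oc1cc(OC)c(OC)c(OC)c1)c1cc(OC)c(O[Si](C(C)C)(C(C)C)C(C)C)c(OC)c1 | intermediate
8 | methyl (2Z)-3-(4-hydroxy-3,5-dimethoxyphenyl)-3-(3,4,5-trimethoxyphenoxy)prop-2-enoate | COC(=O)/C=C(\Oc1cc(OC)c(OC)c(OC)c1)c1cc(OC)c(O)c(OC)c1 | intermediate
9 | (2Z)-3-(4-hydroxy-3,5-dimethoxyphenyl)-3-(3,4,5-trimethoxyphenoxy)prop-2-enoic acid | OC(=O)/C=C(\Oc1cc(OC)c(OC)c(OC)c1)c1cc(OC)c(O)c(OC)c1 | intermediate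
10 | ageconyflavone C, 2-(4-hydroxy-3,5-dimethoxyphenyl)-5,6,7-trimethoxy-4H-chromen-4-one (achiral) | COc1cc(-c2cc(=O)c3c(OC)c(OC)c(OC)cc3o2)cc(OC)c1O | target

Total steps: 5. Longest linear sequence: 5 steps (1 to 10).

Steps most likely to fail:

Step 5 (key step). Protonation at C3 followed by loss of CO2 from the oxocarbenium ion could compete with acylation, as could attack on ring B before ring A. The fallback reverses the polarity at C4a, sets out from 6 and 5 and returns at 10. Bromination of 6 (N-bromosuccinimide, MeCN, 0 °C) would give 2-bromo-3,4,5-trimethoxyphenol F1, whose addition to 5 under the first conditions of step 4 (K2CO3, MeCN, 70 °C, no hydroxide) would give methyl (2Z)-3-(2-bromo-3,4,5-trimethoxyphenoxy)-3-{3,5-dimethoxy-4-[(triisopropylsilyl)oxy]phenyl}prop-2-enoate F2 as the vinyl ether. Bromine–lithium exchange (t-BuLi, 2 equiv, THF, −90 °C) and attack of the aryllithium on the cis ester (Parham cyclisation) would close ring C to 2-{3,5-dimethoxy-4-[(triisopropylsilyl)oxy]phenyl}-5,6,7-trimethoxy-4H-chromen-4-one F3, from which Bu4NF (THF, 0 °C) would release 10.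

Step 4. The silyl group could migrate from the ring B oxygen to the phenoxide of 6; the ring B phenoxide so formed is a push–pull ynoate that no longer accepts the nucleophile, and conversion would stall. The fallback uses an ether that cannot be transferred, sets out from 5 and returns at 10. Bu4NF added to 5 in the presence of benzyl bromide (THF, 0 to 25 °C), so that the phenoxide is benzylated as it forms, would give methyl 3-[4-(benzyloxy)-3,5-dimethoxyphenyl]prop-2-ynoate F4, and addition of 6 (K2CO3, MeCN, 70 °C) would give methyl (2Z)-3-[4-(benzyloxy)-3,5-dimethoxyphenyl]-3-(3,4,5-trimethoxyphenoxy)prop-2-enoate F5 as the vinyl ether. Saponification (aq NaOH, MeOH, 50 °C) would give (2Z)-3-[4-(benzyloxy)-3,5-dimethoxyphenyl]-3-(3,4,5-trimethoxyphenoxy)prop-2-enoic acid F6 as the cyclisation substrate. Ring closure under an activation that spares the benzyl ether ((CF3CO)2O, CH2Cl2, 0 to 25 °C) would give 2-[4-(benzyloxy)-3,5-dimethoxyphenyl]-5,6,7-trimethoxy-4H-chromen-4-one F7, and hydrogenolysis (H2, Pd/C, EtOAc, 25 °C) would give 10.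

Step 3. The acetylide could add a second time, to the ynoate as it forms or twice at the chloroformate, which would give dialkynyl ketone and carbinol. The fallback sets out from 3 and returns at 5. The acetylide 4 would be trapped with CO2 (gas, −78 to 0 °C), whose carboxylate product cannot be attacked again, to give after acidification 3-{3,5-dimethoxy-4-[(triisopropylsilyl)oxy]phenyl}prop-2-ynoic acid F8, and O-methylation (MeI, K2CO3, DMF, 25 °C) would then give 5.

Further compounds
F1 | step 5 | 2-bromo-3,4,5-trimethoxyphenol | COc1cc(O)c(Br)c(OC)c1OC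
F2 | step 5 | methyl (2Z)-3-(2-bromo-3,4,5-trimethoxyphenoxy)-3-{3,5-dimethoxy-4-[(triisopropylsilyl)oxy]phenyl}prop-2-enoate | COC(=O)/C=C(\Oc1cc(OC)c(OC)c(OC)c1Br)c1cc(OC)c(O[Si](C(C)C)(C(C)C)C(C)C)c(OC)c1
F3 | step 5 | 2-{3,5-dimethoxy-4-[(triisopropylsilyl)oxy]phenyl}-5,6,7-trimethoxy-4H-chromen-4-one | COc1cc(-c2cc(=O)c3c(OC)c(OC)c(OC)cc3o2)cc(OC)c1O[Si](C(C)C)(C(C)C)C(C)C
F4 | step 4 | methyl 3-[4-(benzyloxy)-3,5-dimethoxyphenyl]prop-2-ynoate | COC(=O)C#Cc1cc(OC)c(OCc2ccccc2)c(OC)c1
F5 | step 4 | methyl (2Z)-3-[4-(benzyloxy)-3,5-dimethoxyphenyl]-3-(3,4,5-trimethoxyphenoxy)prop-2-enoate | COC(=O)/C=C(\Oc1cc(OC)c(OC)c(OC)c1)c1cc(OC)c(OCc2ccccc2)c(OC)c1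
F6 | step 4 | (2Z)-3-[4-(benzyloxy)-3,5-dimethoxyphenyl]-3-(3,4,5-trimethoxyphenoxy)prop-2-enoic acid | OC(=O)/C=C(\Oc1cc(OC)c(OC)c(OC)c1)c1cc(OC)c(OCc2ccccc2)c(OC)c1
F7 | step 4 | 2-[4-(benzyloxy)-3,5-dimethoxyphenyl]-5,6,7-trimethoxy-4H-chromen-4-one | COc1cc(-c2cc(=O)c3c(OC)c(OC)c(OC)cc3o2)cc(OC)c1OCc1ccccc1
F8 | step 3 | 3-{3,5-dimethoxy-4-[(triisopropylsilyl)oxy]phenyl}prop-2-ynoic acid | OC(=O)C#Cc1cc(OC)c(O[Si](C(C)C)(C(C)C)C(C)C)c(OC)c1
A1 | direct plan | 3,4,5-trimethoxyphenol | COc1cc(O)cc(OC)c1OC
A2 | direct plan | 1-(6-hydroxy-2,3,4-trimethoxyphenyl)ethan-1-one | CC(=O)c1c(O)cc(OC)c(OC)c1OC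
A3 | direct plan | 5,6,7-trimethoxy-4H-chromen-4-one | COc1cc2occc(=O)c2c(OC)c1OC
A4 | direct plan | (5,6,7-trimethoxy-4-oxo-4H-chromen-2-yl)zinc chloride | COc1cc2oc([Zn]Cl)cc(=O)c2c(OC)c1OC
A5 | direct plan | 4-bromo-2,6-dimethoxyphenol | COc1cc(Br)cc(OC)c1O
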